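**Retrosynthetic overview**

- Enabling feature: in the docosanoate chain, C4 and C5 (counted from the ester carbon C1) are both unsubstituted CH2 carbons flanked by CH2 groups (C3 and C6). Cutting C4–C5 therefore leaves two primary, unstabilised carbon radicals, with C4 three carbons away from C1.
- Key disconnection C4–C5: each radical carbon is given one extra CO2H as a traceless activating group. The ester half then becomes a glutaric acid half-ester, made from glutaric anhydride 1 and benzyl alcohol 2 (half-ester 3); the alkyl half becomes nonadecanoic acid 4.
- Forward: crossed Kolbe electrolysis of 3 and 4 generates radicals 5 and 6 at the anode; their combination gives target 7 with loss of two CO2.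
- Rings: none is formed. The phenyl ring arrives intact in 2, and the target has no stereocentre.

Key step: step 2

Assumption: glutaric anhydride, benzyl alcohol and nonadecanoic acid are taken as commercial materials; the target is achiral, so no step has to set or protect a configuration.

**Step 1**
Reactants: 1 glutaric anhydride; 2 benzyl alcohol
Product: 3 5-(benzyloxy)-5-oxopentanoic acid (monobenzyl glutarate)
Conditions: BnOH (1.0 equiv), DMAP (5 mol%), toluene, 80 °C; product taken into aq. NaHCO3, re-acidified and extracted
Reagents that add atoms: none
Why: DMAP-catalysed alcoholysis of a cyclic anhydride (nucleophilic acyl substitution) opens the ring only once, so the half-ester should form without diester, and the acid–base extraction removes any neutral material.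

**Step 2**
Reactants: 3 5-(benzyloxy)-5-oxopentanoic acid (5 equiv); 4 nonadecanoic acid (1 equiv)
Product: 7 benzyl docosanoate, via octadecyl radical 5 (not isolated), via 4-benzyloxy-4-oxobutyl radical 6 (not isolated)
Conditions: undivided cell, smooth Pt anode/Pt cathode, KOH (5 mol% of total acid), MeOH, 40–45 °C, constant current ca. 0.25 A cm⁻², polarity reversed periodically, stopped while still faintly acidic; silica gel chromatography (hexane, then 2–5% EtOAc)
Reagents that add atoms: none
Why: At a smooth platinum anode at high current density both carboxylates are oxidised by one electron to acyloxy radicals, which lose CO2 at once to give the primary radicals 5 and 6 in a dense layer at the electrode, where radical–radical combination joins the radical carbon of 5 (C5 of the target) to that of 6 (C4), while protons are reduced to H2 at the cathode. The closest known reaction type is the crossed (mixed) Kolbe electrolysis of a fatty acid with a dicarboxylic acid half-ester, the classical chain extension of long-chain esters. No ring is closed and no stereocentre is created. The selectivity needed is radical combination over further oxidation to carbocations (Hofer–Moest pathway) and cross- over homo-coupling: the first is secured by the substrate, since both radical carbons are unbranched primary CH2 without α-heteroatom, α-carbonyl or α-aryl group (the ester carbonyl of 6 sits three carbons from the radical centre); the second is handled statistically by the five-fold excess of the cheap half-ester 3, so that most of radical 5 should be intercepted by 6, and the homo-coupling products hexatriacontane (hydrocarbon) and dibenzyl adipate (diester) bracket 7 in polarity and should separate easily. The benzyl ester is expected to survive because the carboxylate-buffered, still acidic methanol holds no free methoxide and the unactivated arene is not discharged in competition with the carboxylate layer.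

**Compound list**

1 | glutaric anhydride | O=C1CCCC(=O)O1 | starting material
2 | benzyl alcohol | OCc1ccccc1 | starting material
3 | 5-(benzyloxy)-5-oxopentanoic acid (monobenzyl glutarate) | OC(=O)CCCC(=O)OCc1ccccc1 | intermediate
4 | nonadecanoic acid | CCCCCCCCCCCCCCCCCCC(=O)O | starting material
5 | octadecyl radical | CCCCCCCCCCCCCCCCC[CH2] | intermediate
6 | 4-benzyloxy-4-oxobutyl radical | [CH2]CCC(=O)OCc1ccccc1 | intermediate
7 | benzyl docosanoate | CCCCCCCCCCCCCCCCCCCCCC(=O)OCc1ccccc1 | target

**Step count and risks**

Total step count: 2. Longest linear sequence: 2 steps (1 → 3 → 7); acid 4 enters at step 2.

The route has only two steps, so both are ranked here instead of three.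

Step 2 (highest risk). What may go wrong: statistical homo-coupling of each radical consuming the limiting acid, over-oxidation of the radicals to cations giving methyl ethers and alkenes, slow methanolysis of the benzyl ester if the electrolyte turns basic, and passivation of the anode by waxy hydrocarbon. Fallback: a polar B-alkyl Suzuki–Miyaura coupling that forms the same C4–C5 bond without radicals or methanol. It sets out from benzyl alcohol 2, which is acylated with 4-bromobutanoyl chloride (O=C(Cl)CCCBr; Et3N, CH2Cl2, 0 °C) to benzyl 4-bromobutanoate F1. Separately, 1-octadecene (C=CCCCCCCCCCCCCCCCC) is hydroborated anti-Markovnikov with 9-BBN in THF to B-octadecyl-9-borabicyclo[3.3.1]nonane F2. F2 is coupled in the same pot with F1 (Pd(OAc)2, PCy3, K3PO4·H2O, THF, rt; conditions known for unactivated primary alkyl bromides and tolerant of esters), and the fallback returns to the route at 7.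

Step 1 (lower risk). What may go wrong: hydrolysis of the anhydride by adventitious water to glutaric acid (a diacid that would couple at both ends in step 2), or incomplete opening that carries benzyl alcohol forward. Fallback: desymmetrisation of the diester instead of the anhydride. It sets out from benzyl alcohol 2, which is condensed twice with glutaric acid (OC(=O)CCCC(=O)O; TsOH cat., toluene, Dean–Stark) to dibenzyl glutarate F3. One ester of F3 is then saponified selectively (1.0 equiv aq. KOH, THF–H2O, 0 °C; acid–base extraction), and the fallback returns to the route at 3.

**Further compounds**

F1 | step 2 | benzyl 4-bromobutanoate | BrCCCC(=O)OCc1ccccc1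
F2 | step 2 | B-octadecyl-9-borabicyclo[3.3.1]nonane | CCCCCCCCCCCCCCCCCCB1C2CCCC1CCC2
F3 | step 1 | dibenzyl glutarate | O=C(CCCC(=O)OCc1ccccc1)OCc1ccccc1
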